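**Retrosynthetic overview**

1. Feature: ring B carries the contiguous carbons C8 (H, CH3), C9 (CH3, C11) and C10 (H), with the C9 methyl group cis to the C8 methyl group and to C1, beside the C5=C6 alkene (drimane numbering: ring A = C1–C5 and C10 with gem-dimethyl C4, ring B = C5–C10, C11 = the CH2 to the quinone).
2. The hydroxymethoxyquinone comes from a 2,3,5,6-tetramethoxyaryl group (oxidation, mono-hydrolysis), the C11–aryl bond from an aryllithium and a C9 aldehyde, and the C5=C6 alkene with C7H2 from a C7 ketone.
3. Rings A and B form together: an intramolecular Diels–Alder reaction of an (E)-2-methyl-enal (C9=C10, CHO = C11) with a (Z)-2-siloxydiene (C5 to C8), tethered through C1–C4, makes the C8–C9 and C5–C10 bonds.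
4. The Lewis acid-catalysed cyclisation is planned formyl-endo (trans-fused, 8α-CH3): C9 and C10 are final, C5 later becomes sp2, and C8 is inverted by equilibration beside the C7 ketone that the siloxydiene delivers. A diene with an inside methyl group would not cyclise, so the (Z)-enol ether is kept.
5. Precursor: isobutyronitrile and 5-bromopent-1-ene; methacrylate cross-metathesis before any second alkene exists, Horner–Wadsworth–Emmons olefination, silyl dienol ether, and ester to enal as the last two steps.

Key step: step 8

Remark (numbering): the ring compounds are described with the drimane numbering above; β is the face of ring B that carries the C9 methyl group, α the opposite face.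
Remark (assumption): the (S)-configured oxazaborolidinium ion is assumed to leave open the Re face of C9 of the enal; should the adduct prove antipodal, the (R)-catalyst is used and nothing else changes.

**Route**

Step 1
Reactants: 1 isobutyronitrile; 2 5-bromopent-1-ene
Product: 4 2,2-dimethylhept-6-enenitrile, via lithiated isobutyronitrile 3 (not isolated)
Conditions: LiN(i-Pr)2, THF, −78 °C; then 2, −78 °C → rt
Reagents that add atoms: none
Why: α-alkylation of a nitrile anion, in which the fully deprotonated tertiary carbanion displaces a primary bromide (SN2) and so creates the quaternary carbon C4 with the three methylene groups C3–C1 and the future C10 attached.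

Step 2
Reactants: 4 2,2-dimethylhept-6-enenitrile
Product: 6 2,2-dimethylhept-6-enal, via N-aluminio aldimine 5 (not isolated)
Conditions: i-Bu2AlH, toluene, −78 → 0 °C; then 1 M HCl aq, 0 °C
Reagents that add atoms: water, O
Why: partial reduction of a nitrile with i-Bu2AlH stops at the N-aluminio aldimine, which is hydrolysed on acidic work-up to an α-quaternary aldehyde (the future C5) that can neither enolise nor be over-reduced.

Step 3
Reactants: 6 2,2-dimethylhept-6-enal; 7 methyl methacrylate
Product: 8 methyl (E)-2,7,7-trimethyl-8-oxooct-2-enoate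
Conditions: 7 (5 equiv), RuCl2(H2IMes)(=CH-C6H4-2-O-i-Pr) (second-generation Hoveyda–Grubbs catalyst, 5 mol %), CH2Cl2, 40 °C
Reagents that add atoms: none
Why: olefin cross-metathesis of a terminal alkene with a methacrylate gives the trisubstituted enoate as the (E)-isomer under thermodynamic control (the geometry that later fixes C9 relative to C10), and at this stage the substrate has no second alkene that could divert the carbene into ring-closing metathesis.

Step 4
Reactants: 8 methyl (E)-2,7,7-trimethyl-8-oxooct-2-enoate; 9 diethyl (2-oxobutyl)phosphonate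
Product: 11 methyl (2E,8E)-2,7,7-trimethyl-10-oxododeca-2,8-dienoate, via phosphonate sodium salt 10 (not isolated)
Conditions: 9, NaH, THF, 0 °C; then 8, 0 °C → rt
Reagents that add atoms: none
Why: Horner–Wadsworth–Emmons olefination of the non-enolisable neopentyl aldehyde with a β-ketophosphonate anion gives the (E)-enone (C5=C6, C7=O, ethyl group = C8 and its methyl), and the stabilised anion leaves the hindered enoate alone.

Step 5
Reactants: 11 methyl (2E,8E)-2,7,7-trimethyl-10-oxododeca-2,8-dienoate
Product: 12 methyl (2E,8E,10Z)-10-[(tert-butyldimethylsilyl)oxy]-2,7,7-trimethyldodeca-2,8,10-trienoate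
Conditions: t-BuMe2SiOTf, Et3N, CH2Cl2, −78 → 0 °C
Reagents that add atoms: tert-butyldimethylsilyl trifluoromethanesulfonate, CC(C)(C)[Si](C)(C)OS(=O)(=O)C(F)(F)F
Why: soft enolisation (silyl triflate and amine) of the ethyl ketone gives the cross-conjugated 2-siloxydiene as the (Z)-enol ether, in which the methyl group avoids the vinyl substituent and therefore sits outside in the s-cis diene, while the ester is not enolised under these conditions.

Step 6
Reactants: 12 methyl (2E,8E,10Z)-10-[(tert-butyldimethylsilyl)oxy]-2,7,7-trimethyldodeca-2,8,10-trienoate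
Product: 13 (2E,8E,10Z)-10-[(tert-butyldimethylsilyl)oxy]-2,7,7-trimethyldodeca-2,8,10-trien-1-ol
Conditions: i-Bu2AlH (2.3 equiv), CH2Cl2, −78 °C; KNaC4H4O6 aq (potassium sodium tartrate)
Reagents that add atoms: none
Why: 1,2-reduction of the α,β-unsaturated ester to the allylic alcohol with i-Bu2AlH, which leaves the carbonyl-free silyl dienol ether untouched and is worked up without acid.

Step 7
Reactants: 13 (2E,8E,10Z)-10-[(tert-butyldimethylsilyl)oxy]-2,7,7-trimethyldodeca-2,8,10-trien-1-ol
Product: 14 (2E,8E,10Z)-10-[(tert-butyldimethylsilyl)oxy]-2,7,7-trimethyldodeca-2,8,10-trienal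
Conditions: MnO2 (activated), CH2Cl2, rt; filtered and used at once
Reagents that add atoms: none
Why: MnO2 oxidation is selective for allylic alcohols and neutral, so the (E)-enal is unmasked last, without isomerisation and without loss of the acid-labile silyl dienol ether, which could not have been formed selectively beside a free enal.

Step 8
Reactants: 14 (2E,8E,10Z)-10-[(tert-butyldimethylsilyl)oxy]-2,7,7-trimethyldodeca-2,8,10-trienal
Product: 15 trans-fused decalin aldehyde with C6=C7 silyl enol ether (CHO 9α, CH3 9β, CH3 8α, H 5β, H 10α, gem-dimethyl C4)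
Conditions: (S)-1-(2-methylphenyl)-3,3-diphenyltetrahydro-1H,3H-pyrrolo[1,2-c][1,3,2]oxazaborole (20 mol %), HN(SO2CF3)2 (18 mol %), CH2Cl2 (0.02 M), −78 → −20 °C
Reagents that add atoms: none
Why: The oxazaborolidinium-bound (E)-enal (C9=C10) and the tethered (8E,10Z)-siloxydiene (C5=C6–C7=C8) combine in a concerted, asynchronous [4+2] cycloaddition, the closest known reaction type being the chiral Lewis acid-catalysed type 1 intramolecular Diels–Alder reaction of 2-methyl-2,8,10-trienals to trans-fused octalin aldehydes. Ring B closes as the cyclohexene of the cycloaddition through the new C8–C9 and C5–C10 bonds, and ring A closes in the same event as the six-membered ring that the four-carbon tether C1–C4 spans across the C5–C10 bond, folded as a chair. C9 and C10 are tied to each other by suprafacial addition to the (E)-alkene (C1 cis to the C9 methyl group) and their absolute configuration is set by the catalyst, which is taken to leave open the enal face on which CHO, C10 and CH3 at C9 run clockwise. The formyl-endo, tether-exo transition state, preferred because the acyclic diene leaves the exo side free for the 2-methyl group and the tether while the catalyst-bound formyl group lies under C6–C7, gives the trans ring fusion (5β-H, 10α-H) and puts the outside methyl group of the (Z)-enol ether cis to the formyl group, so C8 arrives as the 8α epimer. What the step must deliver is therefore only enantioface selectivity and the C9–C10 relation, secured by the catalyst and by the enal geometry fixed in step 3, because C5 becomes sp2 in step 14 and C8 is inverted in step 12. The tether enforces the C8–C9/C5–C10 mode against the polarisation of the 2-siloxydiene, which slows the ring closure and is why it is run dilute and cold with a slight deficit of the acid.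

Step 9
Reactants: 15 trans-fused decalin aldehyde; 16 1,2,4,5-tetramethoxybenzene
Product: 18 C11 carbinol (both C11 epimers) carrying the 2,3,5,6-tetramethoxyphenyl group, via 2,3,5,6-tetramethoxyphenyllithium 17 (not isolated)
Conditions: 16, n-BuLi, TMEDA, THF, 0 °C; then 15, −78 °C; H2O at −78 °C
Reagents that add atoms: none
Why: directed ortho-lithiation between two methoxy groups followed by 1,2-addition of the aryllithium to the non-enolisable neopentyl aldehyde, with the C7 ketone masked as its silyl enol ether and a cold quench so that the alkoxide cannot take over the silyl group; the new C11 centre is formed unselectively and is removed in step 11.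

Step 10
Reactants: 18 C11 carbinol
Product: 21 O-alkyl S-methyl xanthate of 18, via sodium alkoxide 19 (not isolated), via sodium xanthate 20 (not isolated)
Conditions: NaN(SiMe3)2, CS2, THF, −78 °C; then MeI, −78 → 0 °C
Reagents that add atoms: carbon disulfide, S=C=S; iodomethane, CI
Why: xanthate formation (alkoxide addition to CS2, then S-methylation), run at −78 °C with CS2 already present so that the alkoxide is trapped before silyl migration from the enol ether oxygen can occur; this is the first half of a Barton–McCombie deoxygenation.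

Step 11
Reactants: 21 O-alkyl S-methyl xanthate
Product: 22 9α-(2,3,5,6-tetramethoxybenzyl) trans-decalin silyl enol ether (CH3 8α, CH3 9β, H 5β, H 10α)
Conditions: n-Bu3SnH, AIBN (cat.), toluene, 100 °C
Reagents that add atoms: none
Why: Barton–McCombie radical deoxygenation, in which the stannyl radical adds to the thiocarbonyl sulfur, the benzylic C–O bond fragments and the stabilised benzylic radical takes hydrogen from n-Bu3SnH, while the quaternary C9 offers no β-hydrogen for a Chugaev elimination and the silyl enol ether is inert to radicals.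

Step 12
Reactants: 22 arylmethyl silyl enol ether
Product: 24 8β-methyl 7-ketone (trans-decalin, CH3 9β, H 5β, H 10α), via 8α-methyl ketone 23 (not isolated)
Conditions: NaOMe, MeOH/THF, rt → 50 °C, to equilibrium; residual 23 separated and resubmitted
Reagents that add atoms: none
Why: methoxide transfers the silyl group to methanol to give ketone 23, and reversible enolisation toward C8 (base-mediated epimerisation α to a ketone) then moves the axial 8α-methyl group, which has 1,3-diaxial contacts with H10 and H6, into the equatorial 8β position of 24, the enolate being protonated from the axial α face anti to the axial C9 methyl group, so that kinetic and thermodynamic preference agree and C8 is set here while C9, C10 and C5 cannot change.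

Step 13
Reactants: 24 8β-methyl 7-ketone
Product: 26 C6=C7 trimethylsilyl enol ether of 24, via lithium enolate 25 (not isolated)
Conditions: LiN(i-Pr)2, Me3SiCl, THF, −78 °C (in situ quench); Et3N, cold NaHCO3 aq
Reagents that add atoms: chlorotrimethylsilane, C[Si](C)(C)Cl
Why: kinetic enolisation removes a proton from the C6 methylene and not from the hindered C8 methine beside the quaternary C9, so the enolate is trapped as the C6=C7 silyl enol ether and the new C8 configuration is not touched.

Step 14
Reactants: 26 trimethylsilyl enol ether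
Product: 27 C5=C6 7-enone (CH3 8β, CH3 9β, H 10α, 9α-CH2Ar)
Conditions: Pd(OAc)2 (1.1 equiv), MeCN, rt
Reagents that add atoms: none
Why: Ito–Saegusa oxidation, in which the palladium enolate bonded at C6 can lose a β-hydride only from C5, so the C5=C6 enone forms without a regiochemical choice, the C5 stereocentre is erased and C8 is not enolised under these neutral conditions.

Step 15
Reactants: 27 C5=C6 7-enone
Product: 29 2,3,5,6-tetramethoxybenzyl octalin with C5=C6 and C7H2 (CH3 8β, CH3 9β, H 10α), via allylic aluminium alkoxide 28 (not isolated)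
Conditions: LiAlH4, AlCl3 (1:3), Et2O, 0 °C → reflux; cold 1 M HCl aq
Reagents that add atoms: none
Why: mixed-hydride hydrogenolysis of a cyclohexenone, in which 1,2-reduction gives the allylic aluminium alkoxide, this ionises to the C5–C6–C7 allyl cation and hydride returns at the secondary terminus C7 and not at the tertiary C5 flanked by the quaternary C4, so the alkene stays at C5=C6, and the ketone is reduced before it can enolise toward C8.

Step 16
Reactants: 29 tetramethoxybenzyl octalin
Product: 30 2,5-dimethoxy-3-{[(1R,2S,8aS)-1,2,5,5-tetramethyl-1,2,3,5,6,7,8,8a-octahydronaphthalen-1-yl]methyl}cyclohexa-2,5-diene-1,4-dione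
Conditions: (NH4)2Ce(NO3)6, MeCN/H2O, 0 °C
Reagents that add atoms: water, O
Why: oxidative demethylation of a 1,4-dimethoxyarene to the p-quinone, in which either para pair of methoxy groups gives the same 3-alkyl-2,5-dimethoxybenzoquinone and the hindered trisubstituted alkene is not attacked at 0 °C.

Step 17
Reactants: 30 dimethoxyquinone
Product: 31 target, 2-hydroxy-5-methoxy-3-{[(1R,2S,8aS)-1,2,5,5-tetramethyl-1,2,3,5,6,7,8,8a-octahydronaphthalen-1-yl]methyl}cyclohexa-2,5-diene-1,4-dione (8S,9R,10S in drimane numbering)
Conditions: KOH, MeOH/H2O, rt; then 1 M HCl aq to pH 2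
Reagents that add atoms: potassium hydroxide, [K+].[OH-]
Why: addition–elimination of hydroxide on a vinylogous ester, selective for the methoxy group beside the alkyl substituent because that group is twisted out of conjugation and its carbon is the more electrophilic, and the hydroxyquinone salt formed resists a second exchange.

**Compound list**

1 | isobutyronitrile | CC(C)C#N | starting material
2 | 5-bromopent-1-ene | C=CCCCBr | starting material
3 | 2-lithio-2-methylpropanenitrile | [Li]C(C)(C)C#N | intermediate
4 | 2,2-dimethylhept-6-enenitrile | C=CCCCC(C)(C)C#N | intermediate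
5 | N-(diisobutylaluminio)-2,2-dimethylhept-6-en-1-imine | C=CCCCC(C)(C)C=N[Al](CC(C)C)CC(C)C | intermediate
6 | 2,2-dimethylhept-6-enal | C=CCCCC(C)(C)C=O | intermediate
7 | methyl methacrylate | C=C(C)C(=O)OC | starting material
8 | methyl (E)-2,7,7-trimethyl-8-oxooct-2-enoate | COC(=O)/C(C)=C/CCCC(C)(C)C=O | intermediate
9 | diethyl (2-oxobutyl)phosphonate | CCC(=O)CP(=O)(OCC)OCC | starting material
10 | sodium salt of diethyl (2-oxobutyl)phosphonate | CCC(=O)[CH-]P(=O)(OCC)OCC.[Na+] | intermediate
11 | methyl (2E,8E)-2,7,7-trimethyl-10-oxododeca-2,8-dienoate | COC(=O)/C(C)=C/CCCC(C)(C)/C=C/C(=O)CC | intermediate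
12 | methyl (2E,8E,10Z)-10-[(tert-butyldimethylsilyl)oxy]-2,7,7-trimethyldodeca-2,8,10-trienoate | COC(=O)/C(C)=C/CCCC(C)(C)/C=C/C(O[Si](C)(C)C(C)(C)C)=C/C | intermediate
13 | (2E,8E,10Z)-10-[(tert-butyldimethylsilyl)oxy]-2,7,7-trimethyldodeca-2,8,10-trien-1-ol | OC/C(C)=C/CCCC(C)(C)/C=C/C(O[Si](C)(C)C(C)(C)C)=C/C | intermediate
14 | (2E,8E,10Z)-10-[(tert-butyldimethylsilyl)oxy]-2,7,7-trimethyldodeca-2,8,10-trienal (cyclisation precursor) | C/C=C(O[Si](C)(C)C(C)(C)C)/C=C/C(C)(C)CCC/C=C(\C)C=O | intermediate
15 | trans-fused decalin aldehyde, C6=C7 tert-butyldimethylsilyl enol ether (CHO 9α, CH3 9β, CH3 8α, H 5β, H 10α) | O=C[C@@]2(C)[C@@H]3CCCC(C)(C)[C@H]3C=C(O[Si](C)(C)C(C)(C)C)[C@H]2C | intermediate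
16 | 1,2,4,5-tetramethoxybenzene | COc1cc(OC)c(OC)cc1OC | starting material
17 | 2,3,5,6-tetramethoxyphenyllithium | [Li]c1c(OC)c(OC)cc(OC)c1OC | intermediate
18 | C11 carbinol of 15 with the 2,3,5,6-tetramethoxyphenyl group (C11 epimers) | COc1cc(OC)c(OC)c(C(O)[C@@]2(C)[C@@H]3CCCC(C)(C)[C@H]3C=C(O[Si](C)(C)C(C)(C)C)[C@H]2C)c1OC | intermediate
19 | sodium alkoxide of 18 | COc1cc(OC)c(OC)c(C([O-])[C@@]2(C)[C@@H]3CCCC(C)(C)[C@H]3C=C(O[Si](C)(C)C(C)(C)C)[C@H]2C)c1OC.[Na+] | intermediate
20 | sodium O-alkyl xanthate of 18 | COc1cc(OC)c(OC)c(C(OC(=S)[S-])[C@@]2(C)[C@@H]3CCCC(C)(C)[C@H]3C=C(O[Si](C)(C)C(C)(C)C)[C@H]2C)c1OC.[Na+] | intermediate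
21 | O-alkyl S-methyl xanthate of 18 | COc1cc(OC)c(OC)c(C(OC(=S)SC)[C@@]2(C)[C@@H]3CCCC(C)(C)[C@H]3C=C(O[Si](C)(C)C(C)(C)C)[C@H]2C)c1OC | intermediate
22 | 9α-(2,3,5,6-tetramethoxybenzyl) trans-decalin, C6=C7 silyl enol ether (CH3 8α, CH3 9β, H 5β, H 10α) | COc1cc(OC)c(OC)c(C[C@@]2(C)[C@@H]3CCCC(C)(C)[C@H]3C=C(O[Si](C)(C)C(C)(C)C)[C@H]2C)c1OC | intermediate
23 | 8α-methyl 7-ketone (trans-decalin, CH3 9β, H 5β, H 10α) | COc1cc(OC)c(OC)c(C[C@@]2(C)[C@@H]3CCCC(C)(C)[C@H]3CC(=O)[C@H]2C)c1OC | intermediate
24 | 8β-methyl 7-ketone (trans-decalin, CH3 9β, H 5β, H 10α) | COc1cc(OC)c(OC)c(C[C@@]2(C)[C@@H]3CCCC(C)(C)[C@H]3CC(=O)[C@@H]2C)c1OC | intermediate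
25 | lithium C6=C7 enolate of 24 | COc1cc(OC)c(OC)c(C[C@@]2(C)[C@@H]3CCCC(C)(C)[C@H]3C=C([O-])[C@@H]2C)c1OC.[Li+] | intermediate
26 | C6=C7 trimethylsilyl enol ether of 24 | COc1cc(OC)c(OC)c(C[C@@]2(C)[C@@H]3CCCC(C)(C)[C@H]3C=C(O[Si](C)(C)C)[C@@H]2C)c1OC | intermediate
27 | C5=C6 7-enone (CH3 8β, CH3 9β, H 10α, 9α-CH2Ar) | COc1cc(OC)c(OC)c(C[C@@]2(C)[C@@H]3CCCC(C)(C)C3=CC(=O)[C@@H]2C)c1OC | intermediate
28 | dichloroaluminium alkoxide of the C7 allylic alcohol (C7 epimers) | COc1cc(OC)c(OC)c(C[C@@]2(C)[C@@H]3CCCC(C)(C)C3=CC(O[Al](Cl)Cl)[C@@H]2C)c1OC | intermediate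
29 | 1,2,4,5-tetramethoxy-3-{[(1R,2S,8aS)-1,2,5,5-tetramethyl-1,2,3,5,6,7,8,8a-octahydronaphthalen-1-yl]methyl}benzene | COc1cc(OC)c(OC)c(C[C@@]2(C)[C@@H]3CCCC(C)(C)C3=CC[C@@H]2C)c1OC | intermediate
30 | 2,5-dimethoxy-3-{[(1R,2S,8aS)-1,2,5,5-tetramethyl-1,2,3,5,6,7,8,8a-octahydronaphthalen-1-yl]methyl}cyclohexa-2,5-diene-1,4-dione | COC1=CC(=O)C(OC)=C(C[C@@]2(C)[C@@H]3CCCC(C)(C)C3=CC[C@@H]2C)C1=O | intermediate
31 | 2-hydroxy-5-methoxy-3-{[(1R,2S,8aS)-1,2,5,5-tetramethyl-1,2,3,5,6,7,8,8a-octahydronaphthalen-1-yl]methyl}cyclohexa-2,5-diene-1,4-dione | COC1=CC(=O)C(O)=C(C[C@@]2(C)[C@@H]3CCCC(C)(C)C3=CC[C@@H]2C)C1=O | target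

**Step count and risks**

Total step count: 17. Longest linear sequence: 17 steps (1 → 31); 7, 9 and 16 are commercial and enter directly.

Steps most likely to fail:

1. Step 8. The ring closure runs against the polarisation of the siloxydiene and may be slow enough for the acidic catalyst to strip the silyl enol ether or to start intermolecular Mukaiyama-type addition. Enantioface control may also erode if the temperature has to be raised, and leakage through the formyl-exo transition state would lower the yield of the trans-fused series. Fallback: setting out from 14, the cyclisation is promoted with the achiral Lewis acid Me2AlCl (CH2Cl2, −78 → −20 °C), which tolerates silyl enol ethers and should give 15 as a racemate together with the mirror-image adduct ent-15 F1. The two are separated by preparative chromatography on a cellulose tris(3,5-dimethylphenylcarbamate) stationary phase, and the route is rejoined at 15, so asymmetric catalysis is replaced by resolution.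

2. Step 15. After ionisation of the allylic aluminium alkoxide the cation may lose a proton to a 5,7-diene or take hydride at C5, which would move the alkene to C6=C7. Fallback: setting out from 27, the carbonyl group is converted into the 1,3-dithiolane of the enone F2 (HSCH2CH2SH, BF3·OEt2, CH2Cl2, 0 °C, kept short to spare C8). The two C–S bonds are then hydrogenolysed with Raney nickel in EtOH, the classical way of removing an enone carbonyl without moving the alkene, and the route is rejoined at 29.

3. Step 12. The epimerisation may be slow, because H8 of 23 is equatorial, or may stop at an equilibrium that leaves much of the 8α ketone. Fallback: setting out from recovered 23, the conditions of steps 13 and 14 give the 8α-methyl trimethylsilyl enol ether F3 and then the 8α-methyl C5=C6 7-enone F4. Kinetic deprotonation of F4 with LiN(i-Pr)2 at −78 °C takes place at the only α′ position, C8, and the lithium 5,7-dienolate F5 is protonated on carbon at −78 °C by 2,6-di-tert-butyl-4-methylphenol from the face anti to the C9 methyl group. This rejoins the route at 27, with kinetic control replacing thermodynamic control.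

Further compounds
F1 | step 8 | ent-15, mirror image of the trans-fused decalin aldehyde | O=C[C@]2(C)[C@H]3CCCC(C)(C)[C@@H]3C=C(O[Si](C)(C)C(C)(C)C)[C@@H]2C
F2 | step 15 | 1,3-dithiolane of enone 27 | COc1cc(OC)c(OC)c(C[C@@]2(C)[C@@H]3CCCC(C)(C)C3=CC4(SCCS4)[C@@H]2C)c1OC
F3 | step 12 | 8α-methyl C6=C7 trimethylsilyl enol ether (from 23) | COc1cc(OC)c(OC)c(C[C@@]2(C)[C@@H]3CCCC(C)(C)[C@H]3C=C(O[Si](C)(C)C)[C@H]2C)c1OC
F4 | step 12 | 8α-methyl C5=C6 7-enone | COc1cc(OC)c(OC)c(C[C@@]2(C)[C@@H]3CCCC(C)(C)C3=CC(=O)[C@H]2C)c1OC
F5 | step 12 | lithium 5,7-dienolate of F4 | COc1cc(OC)c(OC)c(C[C@@]2(C)[C@@H]3CCCC(C)(C)C3=CC([O-])=C2C)c1OC.[Li+]
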